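**Plan**

1. Numbering: ring A is the 2,3-dibromo-4,5-dihydroxybenzyl ring (C1 carries the diarylmethane CH2). Ring B is the ether-bearing ring (C1 CH2–O, C2 CH2–ring A, C3 Br, C4 OH, C5 OH, C6 H).
2. Enabling feature: on ring B, C1 lies para to OH-4, and both carbons ortho to OH-4 are occupied (C3–Br, C5–O). The CH2–O–CH2 bridge is therefore a bis(4-hydroxybenzyl) ether, the kind of link a phenol and formaldehyde form in a resole.
3. Retrosynthesis: remove four O-5 allyl groups; cut one C–O bond of the bridge and both ring-B C1–CH2 bonds, giving two molecules of diarylmethane bisphenol 8 and two of formaldehyde; cut the ring-B C2–CH2 bond (Friedel–Crafts) to benzyl alcohol 4 and 3-bromoveratrole 5; 4 derives from 5-bromovanillin 1.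
4. Forward: no ring is made, both benzene rings are bought. The ring-A benzyl alcohol is prepared (steps 1–3), rings A and B are joined (step 4), the catechols are freed and each O-5 is capped with allyl (steps 5–6), formaldehyde joins two halves (step 7), and Pd(0) removes the allyl groups (step 8). Allyl is chosen because it neither migrates nor hydrolyses in alkaline formaldehyde and leaves under neutral conditions.
5. Stereochemistry (assumption): the target has no stereocentre or stereogenic axis and its SMILES carries no descriptor, so it is achiral and nothing has to be set or protected from scrambling.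

Key step: step 7

**Route**

Step 1
Reactants: 1 5-bromovanillin (3-bromo-4-hydroxy-5-methoxybenzaldehyde)
Product: 2 2,3-dibromo-4-hydroxy-5-methoxybenzaldehyde (5,6-dibromovanillin)
Conditions: Br2 (1.2 equiv), Fe powder (cat.), NaOAc, AcOH, rt → 50 °C
Reagents that add atoms: bromine, BrBr
Why: Fe-catalysed electrophilic aromatic bromination, in which the only open carbons are C2 and C6 and bromine should enter C2, para to the 5-methoxy group and next to the existing bromine, setting the contiguous Br/Br/O/O pattern of ring A.

Step 2
Reactants: 2 2,3-dibromo-4-hydroxy-5-methoxybenzaldehyde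
Product: 3 2,3-dibromo-4,5-dimethoxybenzaldehyde
Conditions: MeI (1.5 equiv), K2CO3, DMF, rt
Reagents that add atoms: iodomethane, CI
Why: Williamson O-methylation of the phenoxide, so that the later Lewis-acid step meets only ethers, while the aldehyde and aryl bromides are inert.

Step 3
Reactants: 3 2,3-dibromo-4,5-dimethoxybenzaldehyde
Product: 4 (2,3-dibromo-4,5-dimethoxyphenyl)methanol
Conditions: NaBH4, THF/MeOH, 0 °C; aqueous work-up
Reagents that add atoms: none
Why: Chemoselective borohydride reduction of the aryl aldehyde to the benzylic alcohol, with aryl bromides and methyl ethers untouched.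

Step 4
Reactants: 4 (2,3-dibromo-4,5-dimethoxyphenyl)methanol; 5 1-bromo-2,3-dimethoxybenzene (3-bromoveratrole, 1.5 equiv)
Product: 6 2-bromo-1-(2,3-dibromo-4,5-dimethoxybenzyl)-3,4-dimethoxybenzene
Conditions: AlCl3 (1.2 equiv), CH2Cl2, 0 °C → rt; ice/1 M HCl
Reagents that add atoms: none
Why: Friedel–Crafts benzylation, in which AlCl3 ionises 4 to a 4-methoxybenzyl-type cation that should attack 5 para to its in-plane 3-methoxy group (the carbon next to Br), because the 2-methoxy group squeezed between Br and OMe is twisted out of conjugation and directs only weakly.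

Step 5
Reactants: 6 2-bromo-1-(2,3-dibromo-4,5-dimethoxybenzyl)-3,4-dimethoxybenzene
Product: 7 3-bromo-4-(2,3-dibromo-4,5-dihydroxybenzyl)benzene-1,2-diol
Conditions: BBr3 (8 equiv), CH2Cl2, −78 °C → rt; ice-water, under N2
Reagents that add atoms: none
Why: BBr3 cleavage of all four aryl methyl ethers (Lewis adduct, bromide attack on methyl, hydrolysis of the aryl borates), which leaves the aryl bromides and the diarylmethane CH2 untouched.

Step 6
Reactants: 7 3-bromo-4-(2,3-dibromo-4,5-dihydroxybenzyl)benzene-1,2-diol
Product: 8 6-allyloxy-3-(5-allyloxy-2,3-dibromo-4-hydroxybenzyl)-2-bromophenol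
Conditions: NaH (4.2 equiv), degassed DMF, 0 °C; allyl bromide (2.05 equiv), 0 °C → rt; then 1 M HCl
Reagents that add atoms: allyl bromide, C=CCBr
Why: Regioselective Williamson O-alkylation of catechol dianions, in which the O-5 oxyanion of each ring (conjugate acid pKa about 13, unhindered) is far more nucleophilic than the O-4 oxyanion (pKa about 8, flanked by Br and O) and the bromophenoxide left after the first allylation reacts more slowly than the untouched dianion of the other ring, so two equivalents of allyl bromide should cap exactly the two O-5 positions.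

Step 7
Reactants: 8 6-allyloxy-3-(5-allyloxy-2,3-dibromo-4-hydroxybenzyl)-2-bromophenol (two molecules); 9 formaldehyde (two molecules incorporated, used in excess as paraformaldehyde)
Product: 11 bis[5-allyloxy-2-(5-allyloxy-2,3-dibromo-4-hydroxybenzyl)-3-bromo-4-hydroxybenzyl] ether, via benzylic alcohol 10 (not isolated)
Conditions: (CH2O)n (10 equiv), NaOH (2.5 equiv), H2O/1,4-dioxane, N2, 40 °C; AcOH to pH 6, EtOAc extraction, concentration; then PhMe, 4 Å MS, 100 °C
Reagents that add atoms: formaldehyde (9), C=O
Why: Lederer–Manasse hydroxymethylation followed by resole-type ether formation: the phenoxide of OH-4 on ring B has Br on one ortho carbon (C3) and the allyloxy group on the other (C5), so it can add to formaldehyde only through the para carbon C1, and tautomerisation gives the 4-hydroxybenzyl alcohol 10. After neutralisation, warming with removal of water lets one molecule of 10 lose water to a para-quinone methide, which the primary hydroxyl of a second molecule captures by 1,6-addition to close the CH2–O–CH2 bridge. The closest known reactions are the para-hydroxymethylation of 2,6-disubstituted phenols with alkaline formaldehyde and the thermal self-etherification of the resulting 4-hydroxybenzyl alcohols. No ring is closed and no stereocentre is formed. The step needs site selectivity for C1 of ring B and O- rather than C-capture of the quinone methide: ring A is inert because both ortho positions and the para position of its OH-4 are substituted, the fixed allyl ethers keep any phenoxide from activating C6 of either ring, and with no phenol-activated free carbon left, formaldehyde in excess and a temperature well below that at which such ethers extrude formaldehyde to methylene bridges, the benzylic hydroxyl is the only productive nucleophile, capture by the hindered phenols or by water being reversible.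

Step 8
Reactants: 11 bis[5-allyloxy-2-(5-allyloxy-2,3-dibromo-4-hydroxybenzyl)-3-bromo-4-hydroxybenzyl] ether
Product: 12 bis[3-bromo-2-(2,3-dibromo-4,5-dihydroxybenzyl)-4,5-dihydroxybenzyl] ether (target)
Conditions: Pd(PPh3)4 (10 mol %), morpholine (8 equiv), degassed THF, rt
Reagents that add atoms: none
Why: Tsuji–Trost-type Pd(0) deallylation, in which oxidative addition of each aryl allyl ether gives a π-allylpalladium phenoxide whose allyl group passes to morpholine, under aprotic, mildly basic conditions at room temperature that should leave the di-ortho-substituted, electron-rich aryl bromides and the acid-labile bis(4-hydroxybenzyl) ether intact.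

**Compound list**

1 | 5-bromovanillin (3-bromo-4-hydroxy-5-methoxybenzaldehyde) | COc1cc(C=O)cc(Br)c1O | starting material
2 | 2,3-dibromo-4-hydroxy-5-methoxybenzaldehyde | COc1cc(C=O)c(Br)c(Br)c1O | intermediate
3 | 2,3-dibromo-4,5-dimethoxybenzaldehyde | COc1cc(C=O)c(Br)c(Br)c1OC | intermediate
4 | (2,3-dibromo-4,5-dimethoxyphenyl)methanol | COc1cc(CO)c(Br)c(Br)c1OC | intermediate
5 | 1-bromo-2,3-dimethoxybenzene (3-bromoveratrole) | COc1cccc(Br)c1OC | starting material
6 | 2-bromo-1-(2,3-dibromo-4,5-dimethoxybenzyl)-3,4-dimethoxybenzene | COc1ccc(Cc2cc(OC)c(OC)c(Br)c2Br)c(Br)c1OC | intermediate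
7 | 3-bromo-4-(2,3-dibromo-4,5-dihydroxybenzyl)benzene-1,2-diol | Oc1ccc(Cc2cc(O)c(O)c(Br)c2Br)c(Br)c1O | intermediate
8 | 6-allyloxy-3-(5-allyloxy-2,3-dibromo-4-hydroxybenzyl)-2-bromophenol | C=CCOc1ccc(Cc2cc(OCC=C)c(O)c(Br)c2Br)c(Br)c1O | intermediate
9 | formaldehyde (used as paraformaldehyde) | C=O | starting material
10 | 6-allyloxy-3-(5-allyloxy-2,3-dibromo-4-hydroxybenzyl)-2-bromo-4-(hydroxymethyl)phenol | C=CCOc1cc(CO)c(Cc2cc(OCC=C)c(O)c(Br)c2Br)c(Br)c1O | intermediate
11 | bis[5-allyloxy-2-(5-allyloxy-2,3-dibromo-4-hydroxybenzyl)-3-bromo-4-hydroxybenzyl] ether | O(Cc1cc(OCC=C)c(O)c(Br)c1Cc1cc(OCC=C)c(O)c(Br)c1Br)Cc1cc(OCC=C)c(O)c(Br)c1Cc1cc(OCC=C)c(O)c(Br)c1Br | intermediate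
12 | bis[3-bromo-2-(2,3-dibromo-4,5-dihydroxybenzyl)-4,5-dihydroxybenzyl] ether | Oc1cc(Cc2c(COCc3cc(O)c(O)c(Br)c3Cc3cc(O)c(O)c(Br)c3Br)cc(O)c(O)c2Br)c(Br)c(Br)c1O | target

**Step count and risks**

Total: 8 steps. Longest linear sequence: 8 steps (1 → 2 → 3 → 4 → 6 → 7 → 8 → 11 → 12); 5 and 9 enter as bought materials.

Step 7. The phenoxide of 8 is deactivated by Br-3 and its para carbon is flanked by the bulky benzyl group. C-addition to formaldehyde may therefore lag behind Cannizzaro consumption of the aldehyde, and alcohol 10 formed beside unreacted phenoxide may drain into methylene-bridged dimers. The fallback sets out from 8 and returns at 10. A Duff formylation (hexamethylenetetramine, AcOH, 110 °C, then aqueous HCl) introduces the C1 carbon as an aldehyde under acidic conditions and should give 5-allyloxy-2-(5-allyloxy-2,3-dibromo-4-hydroxybenzyl)-3-bromo-4-hydroxybenzaldehyde F1. NaBH4 (THF/MeOH, 0 °C) reduces F1 to 10, which is then isolated and carried through the thermal etherification stage of step 7 to 11.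

Step 6. The two oxyanions of each catechol may not be told apart cleanly (alkylation at O-4, over-allylation), and the polyanion is easily oxidised. The fallback sets out from 7 and returns at 12, using steric rather than electronic control and a fluoride-labile group. TIPSCl (2.2 equiv) and imidazole in DMF should silylate the less hindered O-5 of each ring, any silyl group landing on O-4 relaxing to the same isomer by O→O migration, to give 2-bromo-3-(2,3-dibromo-4-hydroxy-5-triisopropylsilyloxybenzyl)-6-triisopropylsilyloxyphenol F2. Hydroxymethylation with paraformaldehyde and Et3N in MeCN (an amine base in place of hydroxide, to spare the silyl ethers) leads to 2-bromo-3-(2,3-dibromo-4-hydroxy-5-triisopropylsilyloxybenzyl)-4-(hydroxymethyl)-6-triisopropylsilyloxyphenol F3. Warming F3 in toluene over molecular sieves condenses it to bis[3-bromo-2-(2,3-dibromo-4-hydroxy-5-triisopropylsilyloxybenzyl)-4-hydroxy-5-triisopropylsilyloxybenzyl] ether F4. TBAF buffered with AcOH (THF, 0 °C) then frees 12.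

Step 8. Pd(0) may add to the C–Br bonds (hydrodebromination), the amine may open the labile bis(4-hydroxybenzyl) ether through a quinone methide, and the catechols may oxidise in the basic medium. The fallback sets out from 11 and returns at 12 without Pd(0) or amine. Isomerisation of the four allyl ethers with H2-activated [Ir(cod)(PMePh2)2]PF6 (THF, rt) should give bis[3-bromo-2-(2,3-dibromo-4-hydroxy-5-((E)-prop-1-enyloxy)benzyl)-4-hydroxy-5-((E)-prop-1-enyloxy)benzyl] ether F5. Its enol ether groups are then hydrolysed with dilute aqueous acid (0.1 M HCl, acetone–water, 0 °C → rt), a reaction expected to outrun ionisation of the benzylic ether, to give 12.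

**Further compounds**

F1 | step 7 | 5-allyloxy-2-(5-allyloxy-2,3-dibromo-4-hydroxybenzyl)-3-bromo-4-hydroxybenzaldehyde | C=CCOc1cc(C=O)c(Cc2cc(OCC=C)c(O)c(Br)c2Br)c(Br)c1O
F2 | step 6 | 2-bromo-3-(2,3-dibromo-4-hydroxy-5-triisopropylsilyloxybenzyl)-6-triisopropylsilyloxyphenol | CC(C)[Si](Oc1ccc(Cc2cc(O[Si](C(C)C)(C(C)C)C(C)C)c(O)c(Br)c2Br)c(Br)c1O)(C(C)C)C(C)C
F3 | step 6 | 2-bromo-3-(2,3-dibromo-4-hydroxy-5-triisopropylsilyloxybenzyl)-4-(hydroxymethyl)-6-triisopropylsilyloxyphenol | CC(C)[Si](Oc1cc(CO)c(Cc2cc(O[Si](C(C)C)(C(C)C)C(C)C)c(O)c(Br)c2Br)c(Br)c1O)(C(C)C)C(C)C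
F4 | step 6 | bis[3-bromo-2-(2,3-dibromo-4-hydroxy-5-triisopropylsilyloxybenzyl)-4-hydroxy-5-triisopropylsilyloxybenzyl] ether | O(Cc1cc(O[Si](C(C)C)(C(C)C)C(C)C)c(O)c(Br)c1Cc1cc(O[Si](C(C)C)(C(C)C)C(C)C)c(O)c(Br)c1Br)Cc1cc(O[Si](C(C)C)(C(C)C)C(C)C)c(O)c(Br)c1Cc1cc(O[Si](C(C)C)(C(C)C)C(C)C)c(O)c(Br)c1Br
F5 | step 8 | bis[3-bromo-2-(2,3-dibromo-4-hydroxy-5-((E)-prop-1-enyloxy)benzyl)-4-hydroxy-5-((E)-prop-1-enyloxy)benzyl] ether | O(Cc1cc(O/C=C/C)c(O)c(Br)c1Cc1cc(O/C=C/C)c(O)c(Br)c1Br)Cc1cc(O/C=C/C)c(O)c(Br)c1Cc1cc(O/C=C/C)c(O)c(Br)c1Br
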